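A small charge of initiator, 3.1 mol% of the starting material, has to carry a chain through two carriers. The two flasks differ in their coupling partner.

- larch: starting material 20 mM; coupling partner 1.50 equiv; protic impurity 10.0 mM; initiator 3.1 mol%; time 40 s
- maple: starting material 20 mM; coupling partner 1.80 equiv; protic impurity 10.0 mM; initiator 3.1 mol%; time 40 s

    initiator → 2 initiating radical (k1 = 0.00202 s⁻¹)
    starting material + initiating radical → capped initiator + first chain carrier (k2 = 3.47 × 10⁶ M⁻¹ s⁻¹)
    coupling partner + first chain carrier → target + second chain carrier (k3 = 32700 M⁻¹ s⁻¹)
    starting material + second chain carrier → released group + first chain carrier (k4 = 1.35 × 10⁶ M⁻¹ s⁻¹)
    2 first chain carrier → ended chains A (k5 = 3 × 10⁶ M⁻¹ s⁻¹)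
    2 second chain carrier → ended chains B (k6 = 6 × 10⁶ M⁻¹ s⁻¹)
    coupling partner + released group ⇌ idle adduct, settled at all times (K7 = 950 M⁻¹)
    starting material + protic impurity → quenched substrate (k8 = 0.955 M⁻¹ s⁻¹)

- percent here means starting material units held: one ended chains A counts as two
- what is said of released group includes idle adduct
- for a step with 2 of a species take k times the square, and two of it per event
- run time (larch): 40 s

* which of these there is most of at the end, counted by the starting material in it, larch (first chain carrier / target / starting material)
* which of these there is most of at the end, counted by the starting material in it, maple (first chain carrier / target / starting material)
* amount of the one of these that there is most of at the end, in percent of the starting material charged, larch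
* amount of the one of these that there is most of at the end, in percent of the starting material charged, maple

Starting material, the smaller charge in larch, is the limiting reagent, but my own reckoning for this short run is a ledger of the coupling partner, with an even split as the zero of the scale.

1. Each target frees one released group. At the start in larch, the binding constant times free partner is 28, so nearly all of that group binds partner as idle adduct. Each target therefore costs about twice one partner: one enters the target, one idles. I take this even split for the whole run.

2. The starting-material step has a constant of 1.35 × 10⁶ M⁻¹ s⁻¹, far larger than the 32700 M⁻¹ s⁻¹ of the partner step. The partner step is thus the rate-limiting step, and first chain carrier is the resting state.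

3. Initiator holds 0.620 mM, and its half-life of 5.7 min is much longer than the 40 s run, so I hold it at its charge. Balancing radical supply against loss to ended chains A gives a carrier level c = 0.646 µM.

4. The spend constant κ, 2 times the partner-step constant times c, is the pseudo-first-order rate at which free partner goes: 0.0423 s⁻¹. Over the run, a fraction F = 81.6% of the partner is spent.

5. The books for larch: of 30.0 mM partner, 12.2 mM enters target, the same amount idles, and 5.52 mM stays free. Target comes to 61.2%.

6. The books for maple: the same F on 36.0 mM partner gives 73.4%.

7. Target leads in larch, since 38.8% remains for starting material and everything else. It leads in maple too, and the carrier holds 0.00323%.

The forecast names target for larch and target for maple, at 62% and 74%, arguing that a “released group also ties up about one more coupling partner”. My figures are slightly lower.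

The simulation gives target in larch at 62.4%, with starting material at 21.1%, and target in maple at 74.5%, with starting material at 10.9%. The forecast held on both choices and both amounts.

The neighbouring flask is maple with 1.9 mol% of initiator. Since c follows the square root of the initiator charge, κ falls to 0.0331 s⁻¹, and the spent fraction to 73.4%. The even split then puts target at 66.0% and free partner at 26.6% of its charge. The simulated neighbour ends with target at 66.2%, starting material at 17.7% and free partner at 30% of its charge.

The numbers are invented, and the outcome is calculated.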